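**Retrosynthetic overview**

- The route rests on ring A, the 2,6-dihydroxyphenyl ring (a1 carries the acyl group, a2 and a6 the oxygens, a3–a5 are CH). It is assembled, not acylated: a2–a5 come from C3–C6 of 3-hydroxy-2H-pyran-2-one and a1/a6 from the two alkyne carbons of an ethoxy ynone. Bonds a1–a2 and a5–a6 form by cycloaddition, and loss of CO2 aromatises the ring.
- The ethoxy ynone is cut between carbonyl and alkyne: the Weinreb amide of 9-(3,4-dimethoxyphenyl)nonanoic acid plus lithium ethoxyacetylide (LiC≡COEt).
- The chain and ring B come from veratrole and the azelaic half-ester by Friedel–Crafts acylation, then benzylic deoxygenation.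
- Ring order: ring B is bought as veratrole; ring A is the only ring formed (step 5); the ethyl ether and both methyl ethers are cleaved together in the last step.

Key step: step 5

Assumption: ethoxyacetylene is used as its commercial hexane solution, and the ethoxy ynone is taken into the key step soon after isolation, because push–pull ynones of this kind hydrate slowly on storage.

**Route**

Step 1
Reactants: 1 monomethyl azelate (9-methoxy-9-oxononanoic acid); 2 veratrole (1,2-dimethoxybenzene)
Product: 4 keto ester methyl 9-(3,4-dimethoxyphenyl)-9-oxononanoate, via methyl 9-chloro-9-oxononanoate 3 (not isolated)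
Conditions: (COCl)2, cat. DMF, CH2Cl2, 0 °C → rt, evaporate; then 2, AlCl3 (2.5 equiv), CH2Cl2, 0 °C → rt; cold 1 M HCl
Reagents that add atoms: none
Why: Friedel–Crafts acylation, in which the acid chloride made from the half-ester (the methyl ester is inert to oxalyl chloride) should acylate veratrole at C4, para to one methoxy group and the only unhindered activated position, and the deactivated aryl ketone should not react a second time.

Step 2
Reactants: 4 keto ester methyl 9-(3,4-dimethoxyphenyl)-9-oxononanoate
Product: 5 ester methyl 9-(3,4-dimethoxyphenyl)nonanoate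
Conditions: Et3SiH (3 equiv), TFA, 0 °C → rt
Reagents that add atoms: none
Why: Ionic hydrogenation, in which TFA protonates the electron-rich aryl ketone and then ionises the benzylic alcohol, each para-methoxy-stabilised benzylic cation being trapped by hydride from Et3SiH, while the aliphatic methyl ester cannot ionise and should survive.

Step 3
Reactants: 5 ester methyl 9-(3,4-dimethoxyphenyl)nonanoate
Product: 6 Weinreb amide 9-(3,4-dimethoxyphenyl)-N-methoxy-N-methylnonanamide
Conditions: MeNH(OMe)·HCl (1.5 equiv), i-PrMgCl (3 equiv), THF, −20 → 0 °C; aq NH4Cl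
Reagents that add atoms: N,O-dimethylhydroxylamine hydrochloride, Cl.CNOC
Why: Direct ester-to-Weinreb-amide aminolysis, in which the chloromagnesium amide of N,O-dimethylhydroxylamine adds to the unhindered methyl ester and the chelated product resists further attack by the Grignard reagent at low temperature.

Step 4
Reactants: 6 Weinreb amide 9-(3,4-dimethoxyphenyl)-N-methoxy-N-methylnonanamide; 7 ethoxyacetylene
Product: 10 ethoxy ynone 11-(3,4-dimethoxyphenyl)-1-ethoxyundec-1-yn-3-one, via lithium ethoxyacetylide 8 (not isolated), via tetrahedral lithium N,O-chelate 9 (not isolated)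
Conditions: 7 (1.5 equiv), n-BuLi, THF, −78 °C; then 6, −78 → −30 °C; inverse quench into cold aq NaHSO4/Et2O, 0 °C
Reagents that add atoms: none
Why: Weinreb ketone synthesis, in which the acetylide adds once to give the stable five-membered chelate 9 that releases the ynone only on the cold acidic quench, which also holds the liberated amine as its salt so that it cannot add to the ynone.

Step 5
Reactants: 10 ethoxy ynone 11-(3,4-dimethoxyphenyl)-1-ethoxyundec-1-yn-3-one; 11 3-hydroxy-2H-pyran-2-one
Product: 13 ring A mono-ethyl ether 9-(3,4-dimethoxyphenyl)-1-(2-ethoxy-6-hydroxyphenyl)nonan-1-one, via bridged bicyclic lactone 12 (not isolated)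
Conditions: 11 (1.3 equiv), Et3N (0.3 equiv), CH2Cl2, 0 °C → rt, then 40 °C
Reagents that add atoms: none
Why: Proposed new method: Et3N turns 11 into its 3-oxido form, an electron-rich diene with its largest donor coefficient at the remote terminus C6, which bonds to the ethoxy-bearing β-carbon of ynone 10 while the hydroxyl-bearing C3 bonds to the carbon α to the ketone, either in one asynchronous [4+2] event or as Michael addition followed by 6-exo-trig aldol closure of the allenolate onto the C3 carbonyl. The resulting 2-oxabicyclo[2.2.2]octa-5,7-dien-3-one 12 should expel CO2 by retro-Diels–Alder reaction at or just above room temperature, so the six-membered ring A is closed by intermolecular [4+2] annulation (bonds a1–a2 and a5–a6) and emerges aromatic without an oxidant. The closest known reaction types are the amine-promoted Diels–Alder reactions of 3-hydroxy-2-pyrone with electron-poor alkenes and the benzannulation of 2-pyrones with alkynes by cycloaddition and decarboxylation; the pairing of the oxidopyrone with an alkoxy ynone is the untested part. No stereocentre is created in 13, because the two bridgehead centres of racemic 12 vanish with the CO2. The step needs the regiochemistry C3-to-acyl carbon, which the matched polarity of oxido donor and ketone acceptor should provide, and C- rather than O-attack of the pyronate on the ynone, which is favoured by keeping the amine substoichiometric and by the fact that only C6 attack feeds an irreversible sequence ending in loss of CO2.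

Step 6
Reactants: 13 ring A mono-ethyl ether 9-(3,4-dimethoxyphenyl)-1-(2-ethoxy-6-hydroxyphenyl)nonan-1-one
Product: 14 malabaricone C, 9-(3,4-dihydroxyphenyl)-1-(2,6-dihydroxyphenyl)nonan-1-one
Conditions: BBr3 (8 equiv), CH2Cl2, −78 °C → rt; degassed ice-water, EtOAc
Reagents that add atoms: none
Why: Lewis-acid ether cleavage, in which BBr3 binds each ether oxygen and bromide removes the alkyl group (the ethyl group helped by chelation of boron between the ring A ether and the ketone), and hydrolysis of the aryl borates on work-up should free all four phenols without touching the ketone or the chain.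

**Compound list**

1 | monomethyl azelate (9-methoxy-9-oxononanoic acid) | COC(=O)CCCCCCCC(=O)O | starting material
2 | veratrole (1,2-dimethoxybenzene) | COc1ccccc1OC | starting material
3 | methyl 9-chloro-9-oxononanoate | COC(=O)CCCCCCCC(=O)Cl | intermediate (not isolated)
4 | methyl 9-(3,4-dimethoxyphenyl)-9-oxononanoate | COC(=O)CCCCCCCC(=O)c1ccc(OC)c(OC)c1 | intermediate
5 | methyl 9-(3,4-dimethoxyphenyl)nonanoate | COC(=O)CCCCCCCCc1ccc(OC)c(OC)c1 | intermediate
6 | 9-(3,4-dimethoxyphenyl)-N-methoxy-N-methylnonanamide | CON(C)C(=O)CCCCCCCCc1ccc(OC)c(OC)c1 | intermediate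
7 | ethoxyacetylene | CCOC#C | starting material
8 | lithium ethoxyacetylide | CCOC#C[Li] | intermediate (not isolated)
9 | lithium 11-(3,4-dimethoxyphenyl)-1-ethoxy-3-[methoxy(methyl)amino]undec-1-yn-3-olate (tetrahedral N,O-chelate) | CCOC#CC(O[Li])(N(C)OC)CCCCCCCCc1ccc(OC)c(OC)c1 | intermediate (not isolated)
10 | 11-(3,4-dimethoxyphenyl)-1-ethoxyundec-1-yn-3-one | CCOC#CC(=O)CCCCCCCCc1ccc(OC)c(OC)c1 | intermediate
11 | 3-hydroxy-2H-pyran-2-one | O=c1occcc1O | starting material
12 | 8-[9-(3,4-dimethoxyphenyl)nonanoyl]-7-ethoxy-4-hydroxy-2-oxabicyclo[2.2.2]octa-5,7-dien-3-one (racemic; both bridgehead centres are lost with CO2) | O=C1OC2C=CC1(O)C(C(=O)CCCCCCCCc1ccc(OC)c(OC)c1)=C2OCC | intermediate (not isolated)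
13 | 9-(3,4-dimethoxyphenyl)-1-(2-ethoxy-6-hydroxyphenyl)nonan-1-one | CCOc1cccc(O)c1C(=O)CCCCCCCCc1ccc(OC)c(OC)c1 | intermediate
14 | malabaricone C, 9-(3,4-dihydroxyphenyl)-1-(2,6-dihydroxyphenyl)nonan-1-one (no stereocentre) | O=C(CCCCCCCCc1ccc(O)c(O)c1)c1c(O)cccc1O | target

**Summary**

Total step count: 6. Longest linear sequence: 6 steps (1 and 2 to 14; 7 and 11 enter directly).

**Steps most likely to fail**

1. Step 5 (the proposed new method).
 - What may go wrong: the pyronate oxygen or the amine adds to the ynone in conjugate fashion; the C6 Michael adduct is protonated and re-aromatises to a 6-alkenyl pyrone instead of closing; or the donor ethoxy group leaves the ynone too weak an acceptor for the cycloaddition to compete.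
 - Fallback (known chemistry, sets out from 6 and comes back at 14, replacing steps 4 to 6): 1,3-dimethoxybenzene (COc1cccc(OC)c1) is lithiated between its two methoxy groups with n-BuLi in THF at 0 °C → rt to give (2,6-dimethoxyphenyl)lithium F1. Addition of Weinreb amide 6 at −78 → 0 °C should give the tetrahedral lithium N,O-chelate F2, which collapses on quenching with 1 M HCl to 1-(2,6-dimethoxyphenyl)-9-(3,4-dimethoxyphenyl)nonan-1-one F3. BBr3 in CH2Cl2 (−78 °C → rt) then cleaves all four methyl ethers to give 14.

2. Step 4.
 - What may go wrong: during the quench the liberated N,O-dimethylhydroxylamine or water adds to the push–pull ynone, and the ynol ether hydrates on acidic contact or on silica, so the ynone is lost before it can be used.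
 - Fallback (sets out from 6 and comes back at 10): the ynone is reached by oxidation, so that no amine is ever present with it. Amide 6 is reduced with i-Bu2AlH in THF at −78 °C to 9-(3,4-dimethoxyphenyl)nonanal F4. Lithium ethoxyacetylide 8 (from 7 and n-BuLi, THF, −78 °C) adds to the aldehyde to give racemic 11-(3,4-dimethoxyphenyl)-1-ethoxyundec-1-yn-3-ol F5 after an NH4Cl quench. Activated MnO2 in CH2Cl2 at rt oxidises the propargylic alcohol to 10, which is isolated by filtration only.

3. Step 1.
 - What may go wrong: the excess AlCl3 required (it is bound by the ester, both ethers and the product ketone) cleaves the methoxy group para to the new ketone, and any oxalyl chloride left after evaporation acylates veratrole.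
 - Fallback (sets out from 2 and comes back at 5, replacing steps 1 and 2): the aryl–chain bond is made by cross-coupling instead of acylation. Veratrole 2 is brominated with NBS in MeCN at rt to 4-bromo-1,2-dimethoxybenzene F6. Purchased methyl non-8-enoate (C=CCCCCCCC(=O)OC) is hydroborated with 9-BBN in THF (0 °C → rt) to methyl 9-(9-borabicyclo[3.3.1]nonan-9-yl)nonanoate F7. B-alkyl Suzuki–Miyaura coupling of F7 with F6 (PdCl2(dppf), K3PO4, THF/DMF/H2O, 60 °C) should give 5 directly.

**Further compounds**

F1 | step 5 | (2,6-dimethoxyphenyl)lithium | COc1cccc(OC)c1[Li]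
F2 | step 5 | lithium 1-(2,6-dimethoxyphenyl)-9-(3,4-dimethoxyphenyl)-1-[methoxy(methyl)amino]nonan-1-olate | COc1cccc(OC)c1C(O[Li])(N(C)OC)CCCCCCCCc1ccc(OC)c(OC)c1
F3 | step 5 | 1-(2,6-dimethoxyphenyl)-9-(3,4-dimethoxyphenyl)nonan-1-one | COc1cccc(OC)c1C(=O)CCCCCCCCc1ccc(OC)c(OC)c1
F4 | step 4 | 9-(3,4-dimethoxyphenyl)nonanal | O=CCCCCCCCCc1ccc(OC)c(OC)c1
F5 | step 4 | 11-(3,4-dimethoxyphenyl)-1-ethoxyundec-1-yn-3-ol (racemic) | CCOC#CC(O)CCCCCCCCc1ccc(OC)c(OC)c1
F6 | step 1 | 4-bromo-1,2-dimethoxybenzene | COc1ccc(Br)cc1OC
F7 | step 1 | methyl 9-(9-borabicyclo[3.3.1]nonan-9-yl)nonanoate | COC(=O)CCCCCCCCB1C2CCCC1CCC2
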